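**Retrosynthetic overview**
1. 15 ⇒ 12 + 13. The C5–alkenyl bond comes from a Suzuki–Miyaura coupling, and both silyl ethers are removed in the same flask.
2. 12 ⇒ 10. Bonds C3a–C7a and C4–C5 form together in an intramolecular alkyne/1,2-diazine Diels–Alder reaction with loss of N2. The benzo ring and the dihydrofuran ring appear in one operation, and the sacrificial pyridazine leaves its Cl at C5.
3. 10 ⇒ 8 + 9. The aryl ether is made by SNAr, so the carbinol C–O bond is never broken.
4. 8 ⇒ 7 ⇒ 3 + 4 + 5. Both stereocentres are set at once on the open chain by a Cu-catalysed B2pin2/enyne/aldehyde coupling. The anti diol maps onto the trans ring.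
5. Ring order: the trimethoxyphenyl ring is bought. The benzo and dihydrofuran rings are formed simultaneously, late in the route.

Ph-BPE is used as the ligand antipode that gives the (1R,2S)-anti adduct. The sense of induction is to be established on the first run.

**Step 1**
Reactants: 1 (trimethylsilyl)acetylene; 2 vinyl bromide
Product: 3 but-3-en-1-yn-1-yl(trimethyl)silane
Conditions: PdCl2(PPh3)2 (1 mol%), CuI (2 mol%), Et3N, THF, 0 °C to rt
Reagents that add atoms: none
Why: Sonogashira coupling of a terminal alkyne with an unhindered vinyl bromide is fast at room temperature, the silyl group blocks the other alkyne terminus, and no stereocentre is formed.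

**Step 2**
Reactants: 3 but-3-en-1-yn-1-yl(trimethyl)silane; 4 3,4,5-trimethoxybenzaldehyde; 5 bis(pinacolato)diboron
Product: 7 (1R,2S)-2-ethynyl-1-(3,4,5-trimethoxyphenyl)propane-1,3-diol, via bis(pinacolboryl) adduct 6 (not isolated)
Conditions: CuCl (5 mol%), Ph-BPE (5.5 mol%; ligand antipode chosen for (1R,2S)-7), NaOt-Bu (10 mol%), THF, 22 °C, 12 h; then MeOH, 3 M aq NaOH, 30% H2O2, 0 °C to rt
Reagents that add atoms: hydrogen peroxide OO
Why: In this Cu-catalysed borylative three-component propargylation, ligand-controlled Cu–B addition to the vinyl terminus gives an enantioenriched allenyl-copper that adds to the aldehyde through a closed six-membered SE2' transition state, setting C1 (R) and the anti C2 centre together, after which basic peroxide converts CH2–B into CH2–OH and strips the alkynyl silane.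

**Step 3**
Reactants: 7 (1R,2S)-2-ethynyl-1-(3,4,5-trimethoxyphenyl)propane-1,3-diol
Product: 8 (1R,2S)-2-{[(triisopropylsilyl)oxy]methyl}-1-(3,4,5-trimethoxyphenyl)but-3-yn-1-ol
Conditions: TIPSCl (1.05 equiv), imidazole, DMF, 0 °C to rt
Reagents that add atoms: triisopropylsilyl chloride CC(C)[Si](Cl)(C(C)C)C(C)C
Why: In this sterically governed silyl ether formation the bulky chlorosilane takes the primary hydroxyl far faster than the hindered secondary benzylic one, TIPS resists base-induced O-to-O migration and survives 200 °C, and no stereocentre is touched.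

**Step 4**
Reactants: 8 (1R,2S)-2-{[(triisopropylsilyl)oxy]methyl}-1-(3,4,5-trimethoxyphenyl)but-3-yn-1-ol; 9 3,6-dichloropyridazine
Product: 10 3-chloro-6-{[(1R,2S)-2-{[(triisopropylsilyl)oxy]methyl}-1-(3,4,5-trimethoxyphenyl)but-3-yn-1-yl]oxy}pyridazine
Conditions: NaH (1.05 equiv), THF, 0 °C; then 9 (1.3 equiv), 0 to 40 °C
Reagents that add atoms: none
Why: Nucleophilic aromatic substitution (addition–elimination) of the alkoxide on the activated dichlorodiazine stops after one chloride because the new alkoxy group deactivates the ring, and since only the O–H bond of 8 is broken both configurations are retained.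

**Step 5**
Reactants: 10 3-chloro-6-{[(1R,2S)-2-{[(triisopropylsilyl)oxy]methyl}-1-(3,4,5-trimethoxyphenyl)but-3-yn-1-yl]oxy}pyridazine
Product: 12 {[(2R,3S)-5-chloro-2-(3,4,5-trimethoxyphenyl)-2,3-dihydro-1-benzofuran-3-yl]methoxy}tri(propan-2-yl)silane, via diazabarrelene cycloadduct 11 (not isolated)
Conditions: 1,3,5-triisopropylbenzene (0.02 M), BHT (10 mol%), Ar, 200 °C, 12–24 h
Reagents that add atoms: none
Why: The intramolecular inverse-electron-demand Diels–Alder reaction of the 1,2-diazine (C3/C6 as diene termini) with the three-atom-tethered terminal alkyne, followed by retro-Diels–Alder loss of N2, is the known way from 3-(but-3-ynyloxy)pyridazines to 2,3-dihydrobenzofurans, builds the benzo and dihydrofuran rings at once, is accelerated by the two tether substituents and the chlorine, fixes Cl at C5 by connectivity alone, and carries the untouched anti (1R,2S) tether centres over as trans (2R,3S).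

**Step 6**
Reactants: 12 {[(2R,3S)-5-chloro-2-(3,4,5-trimethoxyphenyl)-2,3-dihydro-1-benzofuran-3-yl]methoxy}tri(propan-2-yl)silane; 13 (E)-3-(tert-butyldimethylsilyloxy)prop-1-en-1-ylboronic acid pinacol ester
Product: 15 (E)-3-[(2R,3S)-3-(hydroxymethyl)-2-(3,4,5-trimethoxyphenyl)-2,3-dihydro-1-benzofuran-5-yl]prop-2-en-1-ol, via bis-silyl ether 14 (not isolated)
Conditions: Pd(OAc)2 (3 mol%), SPhos (6 mol%), K3PO4, 1,4-dioxane/H2O 10:1, 90 °C; then TBAF (1 M in THF, 6 equiv), 45 °C, same flask
Reagents that add atoms: none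
Why: Suzuki–Miyaura coupling with an electron-rich biaryl phosphine opens the electron-rich aryl chloride and transfers the alkenyl group with retention of the E geometry, and fluoride then cleaves both silyl ethers under non-acidic conditions that spare the ionisable cinnamyl alcohol and both stereocentres.

**Compound list**
1 | (trimethylsilyl)acetylene | C[Si](C)(C)C#C | starting material
2 | vinyl bromide | C=CBr | starting material
3 | but-3-en-1-yn-1-yl(trimethyl)silane | C=CC#C[Si](C)(C)C | intermediate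
4 | 3,4,5-trimethoxybenzaldehyde | COc1cc(C=O)cc(OC)c1OC | starting material
5 | bis(pinacolato)diboron | CC1(C)OB(OC1(C)C)B1OC(C)(C)C(C)(C)O1 | starting material
6 | (1R,2R)-anti O-Bpin borate of 2-[(pinacolboryl)methyl]-1-(3,4,5-trimethoxyphenyl)-4-(trimethylsilyl)but-3-yn-1-ol | COc1cc([C@H](OB2OC(C)(C)C(C)(C)O2)[C@H](CB2OC(C)(C)C(C)(C)O2)C#C[Si](C)(C)C)cc(OC)c1OC | intermediate
7 | (1R,2S)-2-ethynyl-1-(3,4,5-trimethoxyphenyl)propane-1,3-diol | COc1cc([C@H](O)[C@H](CO)C#C)cc(OC)c1OC | intermediate
8 | (1R,2S)-2-{[(triisopropylsilyl)oxy]methyl}-1-(3,4,5-trimethoxyphenyl)but-3-yn-1-ol | COc1cc([C@H](O)[C@H](CO[Si](C(C)C)(C(C)C)C(C)C)C#C)cc(OC)c1OC | intermediate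
9 | 3,6-dichloropyridazine | Clc1ccc(Cl)nn1 | starting material
10 | 3-chloro-6-{[(1R,2S)-2-{[(triisopropylsilyl)oxy]methyl}-1-(3,4,5-trimethoxyphenyl)but-3-yn-1-yl]oxy}pyridazine | COc1cc([C@H](Oc2ccc(Cl)nn2)[C@H](CO[Si](C(C)C)(C(C)C)C(C)C)C#C)cc(OC)c1OC | intermediate
11 | chloro-2,3-diazabicyclo[2.2.2]octa-2,5,7-triene cycloadduct fused to the new dihydrofuran ring (bridgeheads undefined; attack on either diazine face converges on 12) | ClC12N=NC3(C=C1)O[C@@H](c4cc(OC)c(OC)c(OC)c4)[C@H](CO[Si](C(C)C)(C(C)C)C(C)C)C3=C2 | intermediate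
12 | {[(2R,3S)-5-chloro-2-(3,4,5-trimethoxyphenyl)-2,3-dihydro-1-benzofuran-3-yl]methoxy}tri(propan-2-yl)silane | COc1cc([C@@H]2Oc3ccc(Cl)cc3[C@H]2CO[Si](C(C)C)(C(C)C)C(C)C)cc(OC)c1OC | intermediate
13 | (E)-3-(tert-butyldimethylsilyloxy)prop-1-en-1-ylboronic acid pinacol ester | CC(C)(C)[Si](C)(C)OC/C=C/B1OC(C)(C)C(C)(C)O1 | starting material
14 | (2R,3S)-5-[(E)-3-(tert-butyldimethylsilyloxy)prop-1-en-1-yl]-3-{[(triisopropylsilyl)oxy]methyl}-2-(3,4,5-trimethoxyphenyl)-2,3-dihydro-1-benzofuran | COc1cc([C@@H]2Oc3ccc(/C=C/CO[Si](C)(C)C(C)(C)C)cc3[C@H]2CO[Si](C(C)C)(C(C)C)C(C)C)cc(OC)c1OC | intermediate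
15 | (E)-3-[(2R,3S)-3-(hydroxymethyl)-2-(3,4,5-trimethoxyphenyl)-2,3-dihydro-1-benzofuran-5-yl]prop-2-en-1-ol (CNP0077408.1) | COc1cc([C@@H]2Oc3ccc(/C=C/CO)cc3[C@H]2CO)cc(OC)c1OC | target

**Total step count:** 6. There are six isolated products, and steps 2 and 6 are two-stage one-pot operations.
**Longest linear sequence:** 6 (1/2 → 3 → 7 → 8 → 10 → 12 → 15).

**Steps most likely to fail**

Step 5 (most at risk). At 200 °C the secondary, electron-rich benzylic pyridazinyl ether may lose 6-chloropyridazin-3(2H)-one by a retro-ene elimination before it cyclises.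

The fallback sets out from 9, with 8 as partner, and comes back at 15. It activates the diazine and carries the side chain through the cycloaddition at the ester oxidation level.
- A Heck reaction of excess 9 with methyl acrylate (Pd(OAc)2, P(o-tol)3, Et3N, DMF, 100 °C) gives methyl (E)-3-(6-chloropyridazin-3-yl)prop-2-enoate F1.
- The sodium alkoxide of 8 displaces its chloride to give the acrylate-bearing pyridazinyl ether F2.
- The lower LUMO of this ether should let cycloaddition and N2 loss run at about 140–160 °C, giving the dihydrobenzofuranyl acrylate F3.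
- DIBAL-H (CH2Cl2, −78 °C) reduces the ester to the mono-TIPS allylic alcohol F4, and TBAF gives 15.
- The Suzuki coupling is no longer needed.

Step 2. The silyl-capped enyne may give lower diastereo- or enantioselectivity, and direct borylation of the aldehyde may compete.

The fallback sets out from 4 and comes back at 8. It replaces catalytic induction by chirality transfer from a stoichiometric chiral allenylmetal (Marshall-type propargylation).
- Commercial (R)-but-3-yne-1,2-diol is silylated at the primary hydroxyl (TIPSCl, imidazole) to (R)-1-[(triisopropylsilyl)oxy]but-3-yn-2-ol F5.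
- This alcohol is mesylated (MsCl, Et3N) to the (R)-propargylic mesylate F6.
- The mesylate is coupled with 4 using Pd(OAc)2 (5 mol%), PPh3 (5 mol%) and indium monoiodide (InI) in THF/HMPA at rt.
- Anti SN2' attack of zerovalent palladium, transmetalation to the allenylindium and cyclic SE2' addition replace the mesylate with net inversion.
- This gives the anti adduct 8 directly, so steps 1 to 3 are bypassed.

Step 6. Oxidative addition into the electron-rich aryl chloride may be slow enough for protodeboronation of 13 to win.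

The fallback sets out from 9 and 13 and comes back at 14. It moves the cross-coupling ahead of ring construction.
- Suzuki coupling of excess 9, an activated heteroaryl chloride, with 13 (Pd(OAc)2, SPhos, K3PO4, dioxane/H2O, 60 °C) gives the alkenyl chloropyridazine F7.
- The sodium alkoxide of 8 converts it into the alkenyl pyridazinyl ether F8.
- Thermolysis as in step 5 delivers 14, now isolated, which TBAF turns into 15.

**Further compounds**
F1 | step 5 | methyl (E)-3-(6-chloropyridazin-3-yl)prop-2-enoate | COC(=O)/C=C/c1ccc(Cl)nn1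
F2 | step 5 | methyl (E)-3-(6-{[(1R,2S)-2-{[(triisopropylsilyl)oxy]methyl}-1-(3,4,5-trimethoxyphenyl)but-3-yn-1-yl]oxy}pyridazin-3-yl)prop-2-enoate | COc1cc([C@H](Oc2ccc(/C=C/C(=O)OC)nn2)[C@H](CO[Si](C(C)C)(C(C)C)C(C)C)C#C)cc(OC)c1OC
F3 | step 5 | methyl (E)-3-[(2R,3S)-3-{[(triisopropylsilyl)oxy]methyl}-2-(3,4,5-trimethoxyphenyl)-2,3-dihydro-1-benzofuran-5-yl]prop-2-enoate | COc1cc([C@@H]2Oc3ccc(/C=C/C(=O)OC)cc3[C@H]2CO[Si](C(C)C)(C(C)C)C(C)C)cc(OC)c1OC
F4 | step 5 | (E)-3-[(2R,3S)-3-{[(triisopropylsilyl)oxy]methyl}-2-(3,4,5-trimethoxyphenyl)-2,3-dihydro-1-benzofuran-5-yl]prop-2-en-1-ol | COc1cc([C@@H]2Oc3ccc(/C=C/CO)cc3[C@H]2CO[Si](C(C)C)(C(C)C)C(C)C)cc(OC)c1OC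
F5 | step 2 | (R)-1-[(triisopropylsilyl)oxy]but-3-yn-2-ol | C#C[C@@H](O)CO[Si](C(C)C)(C(C)C)C(C)C
F6 | step 2 | (R)-1-[(triisopropylsilyl)oxy]but-3-yn-2-yl methanesulfonate | C#C[C@@H](OS(C)(=O)=O)CO[Si](C(C)C)(C(C)C)C(C)C
F7 | step 6 | 3-chloro-6-[(E)-3-{[tert-butyl(dimethyl)silyl]oxy}prop-1-en-1-yl]pyridazine | CC(C)(C)[Si](C)(C)OC/C=C/c1ccc(Cl)nn1
F8 | step 6 | 3-[(E)-3-{[tert-butyl(dimethyl)silyl]oxy}prop-1-en-1-yl]-6-{[(1R,2S)-2-{[(triisopropylsilyl)oxy]methyl}-1-(3,4,5-trimethoxyphenyl)but-3-yn-1-yl]oxy}pyridazine | COc1cc([C@H](Oc2ccc(/C=C/CO[Si](C)(C)C(C)(C)C)nn2)[C@H](CO[Si](C(C)C)(C(C)C)C(C)C)C#C)cc(OC)c1OC
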